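The route rests on disconnecting the pyranone ring at C3'–C4'. The feature exploited is that O1' is an enol-ester oxygen on the ethyl-bearing C6', C2' is an acyl carbon whose α-carbon C3' carries the bridging CH2, and C4' (bearing OH) is a former carboxyl carbon. An intramolecular Claisen condensation of a (Z)-β-acyloxy enoate therefore forms C3'–C4', closes the pyranone and completes the arylmethyl–pyranone skeleton in one operation. The precursor is the enol ester of methyl 2-methyl-3-oxopentanoate with a 3-(2,6-dibenzyloxy-4-methoxyphenyl)propanoyl group. The chromanone ring and its C2 stereocentre follow by chromone formation and asymmetric conjugate phenylation; the 4-methoxy group fixes the ring-closure regiochemistry.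

Key step: step 6

Remark: primed locants refer to the pyranone ring, unprimed locants to the chromanone.
Assumption: the t-BuPyOx ligand is taken to induce the same sense on this chromone as on simple chromones ((S)-ligand giving 2R), so the (R)-ligand is specified; if the sense were reversed, the other antipode would be used.
Assumption: methoxymethylation of the pyranone is drawn at O4'; an O2' regioisomer would converge on the same target in the last step.

Step 1
Reactants: 1 2,4,6-trihydroxybenzaldehyde
Product: 2 2,6-dihydroxy-4-methoxybenzaldehyde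
Conditions: Me2SO4 (1.0 equiv), K2CO3 (1.0 equiv), acetone, 0 °C → rt
Reagents that add atoms: dimethyl sulfate, COS(=O)(=O)OC
Why: Williamson O-methylation, in which the 4-OH (para to the formyl group and not hydrogen-bonded to it) is the most acidic and most accessible hydroxyl, so one equivalent of base and electrophile should methylate it preferentially.

Step 2
Reactants: 2 2,6-dihydroxy-4-methoxybenzaldehyde
Product: 3 2,6-bis(benzyloxy)-4-methoxybenzaldehyde
Conditions: BnBr (2.5 equiv), K2CO3 (3 equiv), DMF, 60 °C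
Reagents that add atoms: benzyl bromide, BrCc1ccccc1
Why: Williamson etherification of both remaining phenols, with warming in DMF to overcome the hydrogen bond of the second ortho hydroxyl to the aldehyde.

Step 3
Reactants: 3 2,6-bis(benzyloxy)-4-methoxybenzaldehyde, 4 Meldrum's acid
Product: 7 3-[2,6-bis(benzyloxy)-4-methoxyphenyl]propanoic acid, via arylidene Meldrum's acid 5 (not isolated), via benzyl Meldrum's acid 6 (not isolated)
Conditions: HCO2H–Et3N (5:2), 95 °C; then aq. HCl
Reagents that add atoms: water, O
Why: Knoevenagel condensation followed in the same flask by formate transfer hydrogenation of the electron-poor arylidene C=C and hydrolytic decarboxylation of the dioxanedione, a metal-free reduction that leaves the benzyl ethers untouched.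

Step 4
Reactants: 7 3-[2,6-bis(benzyloxy)-4-methoxyphenyl]propanoic acid
Product: 8 3-[2,6-bis(benzyloxy)-4-methoxyphenyl]propanoyl chloride
Conditions: (COCl)2 (1.5 equiv), DMF (cat.), CH2Cl2, 0 °C → rt; evaporate, use crude
Reagents that add atoms: oxalyl chloride, O=C(Cl)C(Cl)=O
Why: acid chloride formation through the Vilsmeier-type chloroiminium intermediate, with both ring positions ortho to the side chain blocked so that Friedel–Crafts closure to an indanone cannot occur.

Step 5
Reactants: 8 3-[2,6-bis(benzyloxy)-4-methoxyphenyl]propanoyl chloride, 9 methyl 2-methyl-3-oxopentanoate (racemic; its stereocentre is lost on enolisation)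
Product: 11 methyl (Z)-3-{3-[2,6-bis(benzyloxy)-4-methoxyphenyl]propanoyloxy}-2-methylpent-2-enoate, via sodium enolate 10 (not isolated)
Conditions: NaH (1.05 equiv), THF, 0 °C; then 8, −78 → 0 °C
Reagents that add atoms: none
Why: O-acylation of a β-keto ester enolate, in which sodium chelation between the enolate and ester oxygens fixes the (Z)-geometry that places the acyloxy group cis to CO2Me, and the fully substituted α-carbon together with the hard acyl chloride disfavours C-acylation.

Step 6
Reactants: 11 methyl (Z)-3-{3-[2,6-bis(benzyloxy)-4-methoxyphenyl]propanoyloxy}-2-methylpent-2-enoate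
Product: 12 3-[2,6-bis(benzyloxy)-4-methoxybenzyl]-6-ethyl-4-hydroxy-5-methyl-2H-pyran-2-one
Conditions: 11 added to LiN(SiMe3)2 (2.5 equiv), THF, −78 → 0 °C; then 1 M aq. HCl
Reagents that add atoms: none
Why: LiN(SiMe3)2 removes a proton from the CH2 alpha to the enol-ester carbonyl of 11, the most acidic C–H present, and the lithium enolate adds to the methyl ester carbonyl that the (Z)-double bond holds next to it, the tetrahedral intermediate then expelling methoxide. The closest known reaction type is the Dieckmann-type intramolecular Claisen condensation that turns O-acyl salicylates into 4-hydroxycoumarins and beta-acyloxy esters into 4-hydroxy-5,6-dihydro-2-pyranones, applied here to a beta-acyloxy enoate. The pyranone ring closes in the 6-exo-trig mode, the enolate carbon C3' attacking the ester carbon C4' whose C=O lies outside the new ring. No stereocentre is formed. The step needs C–C closure to be faster than E1cB loss of the keto-ester enolate from the acyl enolate (ketene formation) and than gamma-deprotonation of the enoate; the (Z)-geometry fixed in step 5, lithium bridging of the two carbonyl oxygens and the low temperature secure this. The excess base converts the product into its lithium pyranonate, which makes the condensation irreversible, and the benzyl and methyl aryl ethers are inert to the amide base.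

Step 7
Reactants: 12 3-[2,6-bis(benzyloxy)-4-methoxybenzyl]-6-ethyl-4-hydroxy-5-methyl-2H-pyran-2-one
Product: 13 3-(2,6-dihydroxy-4-methoxybenzyl)-6-ethyl-4-hydroxy-5-methyl-2H-pyran-2-one
Conditions: H2 (1 atm), Pd/C (10%), EtOAc–MeOH, rt
Reagents that add atoms: none
Why: catalytic hydrogenolysis of the two aryl benzyl ethers, under which the tetrasubstituted pyranone double bond, the lactone and the diarylmethane CH2 are expected to be inert.

Step 8
Reactants: 13 3-(2,6-dihydroxy-4-methoxybenzyl)-6-ethyl-4-hydroxy-5-methyl-2H-pyran-2-one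
Product: 14 3-(3-acetyl-2,6-dihydroxy-4-methoxybenzyl)-6-ethyl-4-hydroxy-5-methyl-2H-pyran-2-one
Conditions: AcOH, BF3·OEt2 (4 equiv), 70 °C; then MeOH–H2O, 50 °C
Reagents that add atoms: acetic acid, CC(=O)O
Why: Friedel–Crafts C-acylation of a phloroglucinol-type ring, where the two open arene positions are equivalent, both pyranone carbons C3' and C5' are substituted, and the chelated ketone deactivates the ring against a second acylation, so a single C-acetyl isomer should result.

Step 9
Reactants: 14 3-(3-acetyl-2,6-dihydroxy-4-methoxybenzyl)-6-ethyl-4-hydroxy-5-methyl-2H-pyran-2-one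
Product: 15 3-[3-acetyl-2-hydroxy-4-methoxy-6-(methoxymethoxy)benzyl]-6-ethyl-4-(methoxymethoxy)-5-methyl-2H-pyran-2-one
Conditions: MOMCl (2.3 equiv), iPr2NEt (3 equiv), CH2Cl2, 0 °C → rt
Reagents that add atoms: chloromethyl methyl ether, COCCl
Why: selective O-alkylation, in which the acidic pyranone hydroxyl and the phenol para to the acetyl group react while the phenol hydrogen-bonded to the acetyl carbonyl stays free for the later ring closure.

Step 10
Reactants: 15 3-[3-acetyl-2-hydroxy-4-methoxy-6-(methoxymethoxy)benzyl]-6-ethyl-4-(methoxymethoxy)-5-methyl-2H-pyran-2-one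
Product: 17 8-{[6-ethyl-4-(methoxymethoxy)-5-methyl-2-oxo-2H-pyran-3-yl]methyl}-5-methoxy-7-(methoxymethoxy)-4H-chromen-4-one, via enaminone 16 (not isolated)
Conditions: Me2NCH(OMe)2 (3 equiv), toluene, 90 °C; evaporate; then AcOH, 50 °C
Reagents that add atoms: N,N-dimethylformamide dimethyl acetal, COC(OC)N(C)C
Why: enaminone formation at the acetyl CH3 followed by acid-promoted 6-endo addition of the free ortho phenol and loss of dimethylamine (the standard enaminone route to 2-unsubstituted chromones), with the methoxy group on the other ortho oxygen ensuring closure only through the hydroxyl next to the CH2 bridge.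

Step 11
Reactants: 17 8-{[6-ethyl-4-(methoxymethoxy)-5-methyl-2-oxo-2H-pyran-3-yl]methyl}-5-methoxy-7-(methoxymethoxy)-4H-chromen-4-one, 18 phenylboronic acid
Product: 19 (2S)-8-{[6-ethyl-4-(methoxymethoxy)-5-methyl-2-oxo-2H-pyran-3-yl]methyl}-5-methoxy-7-(methoxymethoxy)-2-phenyl-2,3-dihydro-4H-chromen-4-one
Conditions: Pd(OCOCF3)2 (10 mol%), (R)-4-tert-butyl-2-(pyridin-2-yl)-4,5-dihydrooxazole [(R)-t-BuPyOx, 12 mol%], NH4PF6 (30 mol%), H2O (5 equiv), ClCH2CH2Cl, 60 °C
Reagents that add atoms: none
Why: asymmetric conjugate addition of an arylboronic acid to a chromone catalysed by cationic divalent palladium (transmetalation, carbopalladation of C2=C3, protonolysis of the palladium enolate), in which the tert-butyl group of the (R)-ligand shields one face of the bound enone so that phenyl is delivered to C2 to set the S configuration.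

Step 12
Reactants: 19 (2S)-8-{[6-ethyl-4-(methoxymethoxy)-5-methyl-2-oxo-2H-pyran-3-yl]methyl}-5-methoxy-7-(methoxymethoxy)-2-phenyl-2,3-dihydro-4H-chromen-4-one
Product: 20 (2S)-8-[(6-ethyl-4-hydroxy-5-methyl-2-oxo-2H-pyran-3-yl)methyl]-5,7-dihydroxy-2-phenyl-2,3-dihydro-4H-chromen-4-one (CNP0326321.1)
Conditions: BCl3 (6 equiv), CH2Cl2, −78 → 0 °C; then H2O, pH 7 buffer
Reagents that add atoms: none
Why: Lewis-acid ether cleavage, in which BCl3 chelated between the C4 carbonyl and the peri C5 methoxy oxygen removes that methyl group and also cleaves both methoxymethyl acetals, while the cold acidic medium and neutral work-up avoid the base-induced ring opening to a chalcone that would erode the C2 configuration.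

Compound list
1 | 2,4,6-trihydroxybenzaldehyde | O=Cc1c(O)cc(O)cc1O | starting material
2 | 2,6-dihydroxy-4-methoxybenzaldehyde | COc1cc(O)c(C=O)c(O)c1 | intermediate
3 | 2,6-bis(benzyloxy)-4-methoxybenzaldehyde | COc1cc(OCc2ccccc2)c(C=O)c(OCc2ccccc2)c1 | intermediate
4 | Meldrum's acid (2,2-dimethyl-1,3-dioxane-4,6-dione) | CC1(C)OC(=O)CC(=O)O1 | starting material
5 | 5-[2,6-bis(benzyloxy)-4-methoxybenzylidene]-2,2-dimethyl-1,3-dioxane-4,6-dione | COc1cc(OCc2ccccc2)c(C=C2C(=O)OC(C)(C)OC2=O)c(OCc2ccccc2)c1 | intermediate (not isolated)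
6 | 5-[2,6-bis(benzyloxy)-4-methoxybenzyl]-2,2-dimethyl-1,3-dioxane-4,6-dione | COc1cc(OCc2ccccc2)c(CC2C(=O)OC(C)(C)OC2=O)c(OCc2ccccc2)c1 | intermediate (not isolated)
7 | 3-[2,6-bis(benzyloxy)-4-methoxyphenyl]propanoic acid | COc1cc(OCc2ccccc2)c(CCC(=O)O)c(OCc2ccccc2)c1 | intermediate
8 | 3-[2,6-bis(benzyloxy)-4-methoxyphenyl]propanoyl chloride | COc1cc(OCc2ccccc2)c(CCC(=O)Cl)c(OCc2ccccc2)c1 | intermediate
9 | methyl 2-methyl-3-oxopentanoate (racemic) | CCC(=O)C(C)C(=O)OC | starting material
10 | sodium (Z)-1-methoxy-2-methyl-1-oxopent-2-en-3-olate | CC/C([O-])=C(\C)C(=O)OC.[Na+] | intermediate (not isolated)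
11 | methyl (Z)-3-{3-[2,6-bis(benzyloxy)-4-methoxyphenyl]propanoyloxy}-2-methylpent-2-enoate | CC/C(OC(=O)CCc1c(OCc2ccccc2)cc(OC)cc1OCc1ccccc1)=C(\C)C(=O)OC | intermediate
12 | 3-[2,6-bis(benzyloxy)-4-methoxybenzyl]-6-ethyl-4-hydroxy-5-methyl-2H-pyran-2-one | CCc1oc(=O)c(Cc2c(OCc3ccccc3)cc(OC)cc2OCc2ccccc2)c(O)c1C | intermediate
13 | 3-(2,6-dihydroxy-4-methoxybenzyl)-6-ethyl-4-hydroxy-5-methyl-2H-pyran-2-one | CCc1oc(=O)c(Cc2c(O)cc(OC)cc2O)c(O)c1C | intermediate
14 | 3-(3-acetyl-2,6-dihydroxy-4-methoxybenzyl)-6-ethyl-4-hydroxy-5-methyl-2H-pyran-2-one | CCc1oc(=O)c(Cc2c(O)c(C(C)=O)c(OC)cc2O)c(O)c1C | intermediate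
15 | 3-[3-acetyl-2-hydroxy-4-methoxy-6-(methoxymethoxy)benzyl]-6-ethyl-4-(methoxymethoxy)-5-methyl-2H-pyran-2-one | CCc1oc(=O)c(Cc2c(O)c(C(C)=O)c(OC)cc2OCOC)c(OCOC)c1C | intermediate
16 | 3-{3-[(E)-3-(dimethylamino)prop-2-enoyl]-2-hydroxy-4-methoxy-6-(methoxymethoxy)benzyl}-6-ethyl-4-(methoxymethoxy)-5-methyl-2H-pyran-2-one | CCc1oc(=O)c(Cc2c(O)c(C(=O)/C=C/N(C)C)c(OC)cc2OCOC)c(OCOC)c1C | intermediate (not isolated)
17 | 8-{[6-ethyl-4-(methoxymethoxy)-5-methyl-2-oxo-2H-pyran-3-yl]methyl}-5-methoxy-7-(methoxymethoxy)-4H-chromen-4-one | CCc1oc(=O)c(Cc2c(OCOC)cc(OC)c3c(=O)ccoc23)c(OCOC)c1C | intermediate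
18 | phenylboronic acid | OB(O)c1ccccc1 | starting material
19 | (2S)-8-{[6-ethyl-4-(methoxymethoxy)-5-methyl-2-oxo-2H-pyran-3-yl]methyl}-5-methoxy-7-(methoxymethoxy)-2-phenyl-2,3-dihydro-4H-chromen-4-one | CCc1oc(=O)c(Cc2c(OCOC)cc(OC)c3c2O[C@H](c2ccccc2)CC3=O)c(OCOC)c1C | intermediate
20 | (2S)-8-[(6-ethyl-4-hydroxy-5-methyl-2-oxo-2H-pyran-3-yl)methyl]-5,7-dihydroxy-2-phenyl-2,3-dihydro-4H-chromen-4-one | CCc1oc(=O)c(Cc2c(O)cc(O)c3c2O[C@H](c2ccccc2)CC3=O)c(O)c1C | target

Total step count: 12 steps.
Longest linear sequence: 12 steps (from 1 to 20); compounds 4, 9 and 18 enter as purchased materials.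

Steps most likely to fail

Step 6 (Dieckmann closure). The acyl enolate may collapse by E1cB expulsion of the keto-ester enolate to a ketene, with recombination at carbon, or the base may remove a gamma-proton of the enoate instead, so that little C3'–C4' closure takes place. The fallback sets out from aldehyde 3 and comes back at 12, building the pyranone separately and attaching it by reductive alkylation. The dianion of methyl 3-oxopentanoate (NaH, then n-BuLi, THF) would be acylated at its gamma-carbon with N-methoxy-N-methylpropanamide to give methyl 4-methyl-3,5-dioxoheptanoate F1. DBU in hot toluene should lactonise this to 6-ethyl-4-hydroxy-5-methyl-2H-pyran-2-one F2. Three-component reductive alkylation of F2 with 3 and Hantzsch ester (L-proline cat., CH2Cl2, rt) would then pass through the Knoevenagel adduct 3-[2,6-bis(benzyloxy)-4-methoxybenzylidene]-6-ethyl-5-methyl-2H-pyran-2,4(3H)-dione F3, whose conjugate reduction delivers 12.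

Step 11 (asymmetric phenylation). Carbopalladation of the electron-rich, 5,8-disubstituted chromone may be slow or poorly face-selective, and the mildly acidic aqueous medium may strip an acetal protecting group. The fallback sets out from 15 and comes back at 19, replacing catalytic induction by cyclisation and resolution. Heating 15 with benzaldehyde and pyrrolidine in ethanol should give, through the chalcone 6-ethyl-3-{2-hydroxy-4-methoxy-6-(methoxymethoxy)-3-[(E)-3-phenylprop-2-enoyl]benzyl}-4-(methoxymethoxy)-5-methyl-2H-pyran-2-one F4, the racemic flavanone 8-{[6-ethyl-4-(methoxymethoxy)-5-methyl-2-oxo-2H-pyran-3-yl]methyl}-5-methoxy-7-(methoxymethoxy)-2-phenyl-2,3-dihydro-4H-chromen-4-one F5 by oxa-Michael closure. Preparative HPLC on an amylose tris(3,5-dimethylphenylcarbamate) phase would separate 19 from its (2R)-antipode F6.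

Step 8 (C-acetylation). The hot Lewis-acidic medium may cleave or scramble the aryl–CH2–pyranone bridge by ipso protonation, or acylation may stop at oxygen without migration to carbon. The fallback sets out from 13 and comes back at 14, using a Houben–Hoesch reaction at low temperature in place of the acylium route. Acetonitrile, ZnCl2 and HCl gas in Et2O at 0 °C should give the ketiminium salt 1-{3-[(6-ethyl-4-hydroxy-5-methyl-2-oxo-2H-pyran-3-yl)methyl]-2,4-dihydroxy-6-methoxyphenyl}ethan-1-iminium chloride F7, and warming in water would hydrolyse it to 14.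

Further compounds
F1 | step 6 | methyl 4-methyl-3,5-dioxoheptanoate | CCC(=O)C(C)C(=O)CC(=O)OC
F2 | step 6 | 6-ethyl-4-hydroxy-5-methyl-2H-pyran-2-one | CCc1oc(=O)cc(O)c1C
F3 | step 6 | 3-[2,6-bis(benzyloxy)-4-methoxybenzylidene]-6-ethyl-5-methyl-2H-pyran-2,4(3H)-dione | CCC1=C(C)C(=O)C(=Cc2c(OCc3ccccc3)cc(OC)cc2OCc2ccccc2)C(=O)O1
F4 | step 11 | 6-ethyl-3-{2-hydroxy-4-methoxy-6-(methoxymethoxy)-3-[(E)-3-phenylprop-2-enoyl]benzyl}-4-(methoxymethoxy)-5-methyl-2H-pyran-2-one | CCc1oc(=O)c(Cc2c(O)c(C(=O)/C=C/c3ccccc3)c(OC)cc2OCOC)c(OCOC)c1C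
F5 | step 11 | racemic 8-{[6-ethyl-4-(methoxymethoxy)-5-methyl-2-oxo-2H-pyran-3-yl]methyl}-5-methoxy-7-(methoxymethoxy)-2-phenyl-2,3-dihydro-4H-chromen-4-one | CCc1oc(=O)c(Cc2c(OCOC)cc(OC)c3c2OC(c2ccccc2)CC3=O)c(OCOC)c1C
F6 | step 11 | (2R)-8-{[6-ethyl-4-(methoxymethoxy)-5-methyl-2-oxo-2H-pyran-3-yl]methyl}-5-methoxy-7-(methoxymethoxy)-2-phenyl-2,3-dihydro-4H-chromen-4-one | CCc1oc(=O)c(Cc2c(OCOC)cc(OC)c3c2O[C@@H](c2ccccc2)CC3=O)c(OCOC)c1C
F7 | step 8 | 1-{3-[(6-ethyl-4-hydroxy-5-methyl-2-oxo-2H-pyran-3-yl)methyl]-2,4-dihydroxy-6-methoxyphenyl}ethan-1-iminium chloride | CCc1oc(=O)c(Cc2c(O)c(C(C)=[NH2+])c(OC)cc2O)c(O)c1C.[Cl-]
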